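A flask this slow shows little at a glance. The red run, which is this very flask followed so far, has 7% of its free monomer in chains at 10.0 min.

common to all: free monomer 0.50 M

|  | initiator | remark | time |
|---|---|---|---|
| red | 47 mM | the very flask that is asked about, followed so far |  |
| green | 94 mM | run made earlier |  |
| flask | 47 mM |  | 30 min |

| run | time / min | monomer in chains / % | free monomer / % |
|---|---|---|---|
| red | 0.667 | 0 | 99 |
| red | 1.00 | 0 | 98 |
| red | 1.50 | 1 | 100 |
| red | 2.50 | 1 | 98 |
| red | 4.00 | 3 | 97 |
| red | 6.00 | 4 | 93 |
| red | 10.0 | 7 | 96 |
| green | 1.50 | 2 | 100 |
| green | 5.00 | 7 | 93 |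
| green | 8.00 | 9 | 89 |
| green | 12.0 | 14 | 85 |
| green | 20.0 | 24 | 75 |
| green | 25.0 | 24 | 69 |
| green | 30.0 | 28 | 66 |

(readings scatter by 1.5 percentage points)

- the average divides the monomer in chains by the number of chains begun, living and dead together
- the earlier runs do not show the number of chains; that part of a forecast is a guess

* average number of monomer units in a chain (chains begun, living or dead) at 30 min
* part of the free monomer that has reacted at 30 min

The green run has twice the initiator and reads 7% in chains at 5.00 min, half the red time, for the same reading. So I take initiator as the concentration that sets the rate, and I treat free monomer as pseudo-first-order. Green's last free monomer reading, 66% at 30.0 min, gives my constant: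

κ = ln(charged / left) / (initiator charge × time) = 0.00246 L mol⁻¹ s⁻¹

This κ, the loss exponent per unit of initiator charge and time, is a reading and carries the scatter. I now run this flask in slow motion with it.

First instants, 4.00 min: reacted 2.73%; red reads 3% in chains.

Middle, 10.0 min: reacted 6.69%; red reads 7% in chains.

End, 30 min: reacted 18.8%.

Red reads 1% in chains at 2.50 min against a scatter of 1.5 percentage points, so the late readings are the ones to watch. Green's two columns sum to 94.0% at 30.0 min, so I read c from free monomer. The readings show no chain count, and I commit to no dp.

The forecast says 17% and 2.2, its c below mine, on this ground: “Rate therefore looks proportional to initiator, not its square root”.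

The flask gives 18.5% reacted and 2.47 units per chain.

    free monomer + initiator → living end + monomer in chains (k = 0.00221 L mol⁻¹ s⁻¹)
    free monomer + living end → monomer in chains + living end, rate k2*[living end]*[free monomer] (k = 0.00308 L mol⁻¹ s⁻¹)
    free monomer + initiator → spent initiator (k = 4.41 × 10⁻⁴ L mol⁻¹ s⁻¹)
    monomer in chains + living end → free monomer + living end, rate k4*[living end] as long as [monomer in chains] is above zero (k = 1.62 × 10⁻⁴ s⁻¹)

My 18.8% stands 0.30 points above the flask. With all else held, this flask's c moves 4 points from 18.5% at 35.9 mM or 58.7 mM of initiator, or at 22.6 min or 37.9 min. Initiator in this flask is down to 12% of its charge at 30.0 min, less than the 82% of free monomer; κ counts the charge, not what remains. For the neighbouring flask with 0.19 M of initiator, κ gives 56.9% at 30 min. That neighbouring flask gives 55.3%.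

(The data are simulated with constants of no real substance, and the scatter is random.)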